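Ring A, the benzene ring, carries its acyl group on a carbon flanked by two hydroxyl-bearing carbons, with the methoxy-bearing carbon para to it. This is the oxygen pattern of a 3,5,7-trioxo ester whose C3 oxygen is methylated. The route therefore disconnects the bond between the acyl-bearing carbon and one neighbouring C–OH carbon. In one operation, Mg(OMe)2 opens a 4-methoxy-2-pyranone bearing the (R)-3-methyl-2-oxopentyl chain at C6 and folds the released chain by Claisen closure into ring A. The methyl ether is already in place, and the stereocentre, bought in (R)-2-methylbutanoic acid, is untouched. Ring A is then joined to the pyranone ring B through a Mannich-derived methylene.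

Key step: step 3

Assumption: (R)-2-methylbutanoic acid 1 is purchased as the single enantiomer; hydroxypyranones and phenols are written as their enol tautomers; ring A is the benzene ring and ring B the pyranone ring of the target.

Step 1
Reactants: 1 (R)-2-methylbutanoic acid
Product: 3 (R)-N-methoxy-N,2-dimethylbutanamide, via acyl imidazole 2 (not isolated)
Conditions: CDI (1.1 equiv), CH2Cl2, 0 °C → rt; then MeNH(OMe)·HCl (1.2 equiv), rt
Reagents that add atoms: N,O-dimethylhydroxylamine hydrochloride, CNOC.Cl
Why: Activation of the acid as its acyl imidazole and aminolysis by the hydroxylamine (Weinreb amide formation) run under near-neutral conditions with no ketene or oxazolone pathway, so the (R)-centre of 1 should be carried over unchanged and no new stereocentre forms.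

Step 2
Reactants: 3 (R)-N-methoxy-N,2-dimethylbutanamide; 4 4-methoxy-6-methylpyran-2-one
Product: 7 4-methoxy-6-[(3R)-3-methyl-2-oxopentyl]pyran-2-one, via lithiated pyranone 5 (not isolated), via tetrahedral lithium adduct 6 (not isolated)
Conditions: 4 (2.0 equiv), LiN(iPr)2 (2.0 equiv), THF, −78 °C; then 3 (1.0 equiv), −78 → −20 °C; aq. NH4Cl
Reagents that add atoms: none
Why: LiN(iPr)2 removes a proton from the C6 methyl group of 4 to give the extended dienolate, which is acylated at that carbon by the Weinreb amide (vinylogous Claisen-type acylation, Weinreb ketone synthesis); the chelated adduct 6 persists until the quench, so over-addition is excluded, the new ketone never meets the base and the methine should keep its configuration.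

Step 3
Reactants: 7 4-methoxy-6-[(3R)-3-methyl-2-oxopentyl]pyran-2-one
Product: 9 (R)-1-(2,6-dihydroxy-4-methoxyphenyl)-2-methylbutan-1-one, via open-chain magnesium diketonate 8 (not isolated)
Conditions: Mg(OMe)2 (4 equiv), MeOH, reflux; then cold 1 M HCl
Reagents that add atoms: none
Why: Attack of methoxide at C2 of 7 cleaves the lactone and releases the ester 8, which is trapped as the magnesium chelate of its 5,7-dione; C6, the carbon between the two ketones, then adds to the ester carbon C1, methoxide is lost and the cyclohexadienone formed tautomerises to the phenol. The closest known reaction type is the Mg(OMe)2-induced ring opening and intramolecular Claisen condensation that turns 6-acylmethyl-2-pyranones and open 3,5,7-trioxo esters into 2-acylphloroglucinols. Ring A closes in a 6-(enolendo)-exo-trig mode, and the C2=C3 double bond of 8 comes out of the pyranone ring with the ester carbon cis to C4 (the 2E isomer by the sequence rules), so C1 sits next to C6. No stereocentre is created; the only one, C8 of 8, is a spectator. The step needs Claisen (C6 to C1) rather than aldol (C2 to C7) folding and retention at C8: magnesium chelation makes C6 the nucleophile and deactivates the C7 carbonyl, the C3 enol ether removes the β-keto ester reactivity of C2, and enolisation of the dione toward C6 leaves the C8–H in place. The C3 methoxy group ends para to the acyl-bearing carbon of ring A, so no later selective O-methylation is required.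

Step 4
Reactants: 10 3-pentanone; 11 malonyl dichloride
Product: 13 6-ethyl-4-hydroxy-5-methylpyran-2-one, via diketo acid chloride 12 (not isolated)
Conditions: 10 (3 equiv), 11 (1 equiv), neat, 0 °C → rt, then 50 °C
Reagents that add atoms: none
Why: The enol of the symmetrical ketone is C-acylated by one acyl chloride group and the enol oxygen of the resulting 1,3-diketone closes onto the second (acylation–lactonisation of a ketone with malonyl dichloride to a 4-hydroxy-2-pyranone), the symmetry of 10 allowing only one regiochemical outcome.

Step 5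
Reactants: 13 6-ethyl-4-hydroxy-5-methylpyran-2-one; 9 (R)-1-(2,6-dihydroxy-4-methoxyphenyl)-2-methylbutan-1-one
Product: 16 3-({2,4-dihydroxy-6-methoxy-3-[(2R)-2-methylbutanoyl]phenyl}methyl)-6-ethyl-4-hydroxy-5-methylpyran-2-one, via Mannich base 14 (not isolated), via methylidene pyrandione 15 (not isolated)
Conditions: 13, Me2N=CH2+ I− (1.0 equiv), MeCN, rt; then 9 (1.5 equiv), 60 °C
Reagents that add atoms: Eschenmoser's salt (N,N-dimethylmethylideneammonium iodide), C=[N+](C)C.[I-]
Why: Mannich reaction at the nucleophilic C3 of 13 gives 14, which on warming loses dimethylamine to the Michael acceptor 15, and this is captured at carbon by electron-rich ring A of 9 (Mannich/elimination/Friedel–Crafts-type conjugate addition); the two open positions of ring A are equivalent, the excess of 9 should hold back a second alkylation, and the remote stereocentre is not touched.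

Compound list
1 | (R)-2-methylbutanoic acid | OC(=O)[C@H](C)CC | starting material
2 | (R)-1-(1H-imidazol-1-yl)-2-methylbutan-1-one | O=C([C@H](C)CC)n1ccnc1 | intermediate (not isolated)
3 | (R)-N-methoxy-N,2-dimethylbutanamide | CON(C)C(=O)[C@H](C)CC | intermediate
4 | 4-methoxy-6-methylpyran-2-one | COc1cc(C)oc(=O)c1 | starting material
5 | 6-(lithiomethyl)-4-methoxypyran-2-one (lithium dienolate of 4) | [Li]Cc1cc(OC)cc(=O)o1 | intermediate (not isolated)
6 | lithium (3R)-2-[methoxy(methyl)amino]-1-(4-methoxy-2-oxo-2H-pyran-6-yl)-3-methylpentan-2-olate, both epimers at C2 | COc1cc(CC(O[Li])(N(C)OC)[C@H](C)CC)oc(=O)c1 | intermediate (not isolated)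
7 | 4-methoxy-6-[(3R)-3-methyl-2-oxopentyl]pyran-2-one | COc1cc(CC(=O)[C@H](C)CC)oc(=O)c1 | intermediate (key-step precursor)
8 | methyl (2E,8R)-3-methoxy-8-methyl-5,7-dioxodec-2-enoate, present as its magnesium 5,7-diketonate | COC(=O)/C=C(/OC)CC(=O)CC(=O)[C@H](C)CC | intermediate (not isolated)
9 | (R)-1-(2,6-dihydroxy-4-methoxyphenyl)-2-methylbutan-1-one | COc1cc(O)c(C(=O)[C@H](C)CC)c(O)c1 | intermediate (key-step product)
10 | 3-pentanone | CCC(=O)CC | starting material
11 | malonyl dichloride | O=C(Cl)CC(Cl)=O | starting material
12 | 4-methyl-3,5-dioxoheptanoyl chloride (racemic, enolisable) | CCC(=O)C(C)C(=O)CC(=O)Cl | intermediate (not isolated)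
13 | 6-ethyl-4-hydroxy-5-methylpyran-2-one | CCc1oc(=O)cc(O)c1C | intermediate
14 | 3-[(dimethylamino)methyl]-6-ethyl-4-hydroxy-5-methylpyran-2-one hydroiodide | CCc1oc(=O)c(C[NH+](C)C)c(O)c1C.[I-] | intermediate (not isolated)
15 | 6-ethyl-5-methyl-3-methylidenepyran-2,4-dione | CCC1=C(C)C(=O)C(=C)C(=O)O1 | intermediate (not isolated)
16 | 3-({2,4-dihydroxy-6-methoxy-3-[(2R)-2-methylbutanoyl]phenyl}methyl)-6-ethyl-4-hydroxy-5-methylpyran-2-one | CCc1oc(=O)c(Cc2c(OC)cc(O)c(C(=O)[C@H](C)CC)c2O)c(O)c1C | target

Total step count: 5. Longest linear sequence: 4 steps (steps 1, 2, 3 and 5); step 4 is a one-step side branch.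

Steps most likely to fail

Step 3 (key step). The lactone may resist opening once the side-chain methylene is deprotonated. The opened chain may condense in the aldol sense (C2 onto C7). Methoxide may cleave the dione by acyl transfer. Prolonged heating may slowly epimerise the methine. The fallback buys ring A and sets out from 3, returning to the route at 9. 1,3,5-Trimethoxybenzene (COc1cc(OC)cc(OC)c1, purchased) would be lithiated with n-BuLi/TMEDA in THF at 0 °C to 2,4,6-trimethoxyphenyllithium F1. This would be added to 3 at −78 °C to give lithium (2R)-1-[methoxy(methyl)amino]-2-methyl-1-(2,4,6-trimethoxyphenyl)butan-1-olate F2, which on quench releases (R)-2-methyl-1-(2,4,6-trimethoxyphenyl)butan-1-one F3. BCl3 in CH2Cl2 (−78 °C → rt) should then cleave the two methyl ethers flanking the carbonyl by chelation-directed dealkylation, passing through (R)-1-(2-hydroxy-4,6-dimethoxyphenyl)-2-methylbutan-1-one F4 and leaving the para ether, to give 9. The price is a Lewis acid next to the stereocentre, so the configurational purity of 9 would have to be checked.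

Step 5. A second alkylation may occur at the remaining open position of ring A. Pyranone 13 may add to 15 to give the methylene-bis-pyranone. Acceptor 15 may also dimerise. The fallback is a block–couple–unblock sequence that sets out from 9 and returns at 16. NBS (1.0 equiv, CH2Cl2, −78 °C) should give (R)-1-(3-bromo-2,6-dihydroxy-4-methoxyphenyl)-2-methylbutan-1-one F5, in which only one position of ring A is open. Coupling of F5 with 14, made from 13 as in step 5 and passing through 15, should give 3-({5-bromo-2,4-dihydroxy-6-methoxy-3-[(2R)-2-methylbutanoyl]phenyl}methyl)-6-ethyl-4-hydroxy-5-methylpyran-2-one F6. Hydrogenolysis of the C–Br bond (H2, Pd/C, NaOAc, EtOAc, rt, stopped at consumption of F6) should then give 16.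

Step 2. Deprotonation may compete at ring C3 instead of the methyl group. Addition of the stabilised dienolate to the α-branched amide may be slow, and proton exchange may consume the anion. The fallback sets out from 3 and returns at 7. 4-Hydroxy-6-methylpyran-2-one (Cc1cc(O)cc(=O)o1, purchased) would be converted with LiN(iPr)2 (2.2 equiv, THF, −78 → 0 °C) into lithium 6-(lithiomethyl)-2-oxo-2H-pyran-4-olate F7. Its 4-oxido group shields ring C3, so only the methyl carbon is metallated, and this dianion is more nucleophilic than 5. Acylation by 3 should give dilithium 6-{(3R)-2-[methoxy(methyl)amino]-3-methyl-2-oxidopentyl}-2-oxo-2H-pyran-4-olate F8 and, after acidic quench, 4-hydroxy-6-[(3R)-3-methyl-2-oxopentyl]pyran-2-one F9. Selective O-methylation of the acidic 4-hydroxyl (Me2SO4, K2CO3 1.0 equiv, acetone, rt) should then give 7.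

Further compounds
F1 | step 3 | 2,4,6-trimethoxyphenyllithium | [Li]c1c(OC)cc(OC)cc1OC
F2 | step 3 | lithium (2R)-1-[methoxy(methyl)amino]-2-methyl-1-(2,4,6-trimethoxyphenyl)butan-1-olate | COc1cc(OC)c(C(O[Li])(N(C)OC)[C@H](C)CC)c(OC)c1
F3 | step 3 | (R)-2-methyl-1-(2,4,6-trimethoxyphenyl)butan-1-one | COc1cc(OC)c(C(=O)[C@H](C)CC)c(OC)c1
F4 | step 3 | (R)-1-(2-hydroxy-4,6-dimethoxyphenyl)-2-methylbutan-1-one | COc1cc(O)c(C(=O)[C@H](C)CC)c(OC)c1
F5 | step 5 | (R)-1-(3-bromo-2,6-dihydroxy-4-methoxyphenyl)-2-methylbutan-1-one | COc1cc(O)c(C(=O)[C@H](C)CC)c(O)c1Br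
F6 | step 5 | 3-({5-bromo-2,4-dihydroxy-6-methoxy-3-[(2R)-2-methylbutanoyl]phenyl}methyl)-6-ethyl-4-hydroxy-5-methylpyran-2-one | CCc1oc(=O)c(Cc2c(OC)c(Br)c(O)c(C(=O)[C@H](C)CC)c2O)c(O)c1C
F7 | step 2 | lithium 6-(lithiomethyl)-2-oxo-2H-pyran-4-olate | [Li]Cc1cc(O[Li])cc(=O)o1
F8 | step 2 | dilithium 6-{(3R)-2-[methoxy(methyl)amino]-3-methyl-2-oxidopentyl}-2-oxo-2H-pyran-4-olate | [Li]Oc1cc(CC(O[Li])(N(C)OC)[C@H](C)CC)oc(=O)c1
F9 | step 2 | 4-hydroxy-6-[(3R)-3-methyl-2-oxopentyl]pyran-2-one | Oc1cc(CC(=O)[C@H](C)CC)oc(=O)c1
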